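The earlier runs and the new flask stem from a simulated flask for an exercise, noise included.

**The turned question.** If the exchange between the two substrates hardly took part, the ratio of left-handed to right-handed product had to fall as conversion rose, so that fall was what I looked for in the earlier runs.

common to all: left-handed substrate 0.34 M; right-handed substrate 0.34 M; gas 11 mM (held)

| run | free catalyst | racemization catalyst | remark | time |
|---|---|---|---|---|
| amber | 11 mM | 3.4 mM | run made earlier |  |
| ochre | 26 mM | 3.4 mM | run made earlier |  |
| violet | 17 mM | 1.7 mM | run made earlier |  |
| flask | 17 mM | 3.4 mM |  | 30 h |

- amber (time / h: left-handed product / %, right-handed product / %): 6.00: 26, 11; 12.0: 28, 11; 20.0: 29, 10; 25.0: 29, 14; 30.0: 31, 12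
- ochre (time / h: left-handed product / %, right-handed product / %): 2.50: 23, 8; 5.00: 40, 15; 8.00: 49, 17; 15.0: 51, 19; 30.0: 51, 17
- violet (time / h: left-handed product / %, right-handed product / %): 2.50: 19, 9; 8.00: 36, 13; 15.0: 41, 15; 20.0: 40, 17; 30.0: 39, 15

(standard deviation of a reading: 1.5 percentage points)

- free catalyst is single-handed; left-handed substrate and right-handed substrate are mirror images of each other, charged as a racemate, each of them at the stated concentration
- at the start none of the gas is in solution
- an excess is below zero if the other one leads

* left-handed product and right-handed product together, in percent of the left-handed substrate and right-handed substrate charged together, at 30 h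
* excess of left-handed product over right-handed product in the product at 30 h
* whether the exchange between left-handed substrate and right-handed substrate keeps pace with the reaction: how far the product's excess at 30 h gets from its value without exchange to its value with instant exchange (above 80% keeps pace, below 20% hardly takes part, else lags behind)

**Frozen ratio.** I summed the last readings of amber, ochre and violet, and left-handed over right-handed product came to 2.75: this reading is the frozen ratio, and with exchange in step it is the selectivity factor. The same sum over the first readings gave 2.43, so the ratio had not fallen. Violet, with c(racemization catalyst) at 1.7 mM, half of the new flask's, still read 2.60 at the end.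

**My reckoning.** I therefore froze the ratio for the new flask, which gave an excess of 46.7% and exchange that keeps pace. Violet carried the same free catalyst, and its totals from 15.0 h onward averaged 55.7%, which I took over as the yield.

**The forecast.** It gave 55%, 45% and keeps pace, in its words: “The flask has twice that amount, so exchange keeps pace.” Its excess stood lower than mine.

**The result.** The flask gave 54.8% and 47.0%, and the exchange keeps pace, at 96% of the way to the excess with instant exchange.

    partner + free catalyst + left-handed substrate → free catalyst + left-handed product (k = 76.0 L² mol⁻² min⁻¹)
    gas ⇌ partner, rate k2*(csat - [partner]) (kL = 0.160 min⁻¹)
    partner + free catalyst + right-handed substrate → free catalyst + right-handed product (k = 27.0 L² mol⁻² min⁻¹)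
    2 partner → self-condensation product (k = 1.60 L mol⁻¹ min⁻¹)
    left-handed substrate + racemization catalyst ⇌ right-handed substrate + racemization catalyst, rate k5*[racemization catalyst]*[left-handed substrate] forward; the back reaction follows from the equilibrium constant (k = 16.0 L mol⁻¹ min⁻¹)
    partner + free catalyst → spent catalyst (k = 1.10 L mol⁻¹ min⁻¹)

**Why it held.** The flask's excess corresponds to a ratio of 2.77, close to the frozen ratio. The path from left-handed substrate to right-handed substrate, both ways, accounts for part of that excess: in the same flask without that path, the excess falls from 47.0% to 33.9%. The flask's yield stopped at 54.8% mainly through the path from partner and free catalyst to spent catalyst, with free catalyst at 0% at 30.0 h. The neighbour charged with 0.068 M of free catalyst reached 95.7% at a ratio of 2.71, with left-handed product at 70.0%.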